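**Plan**
- Retrosynthesis: the five O–Si bonds are cut first, C4=O is traced back to a C4–OEt ether, and the chalcone Cβ–aryl bond is cut (Heck). Then C2–C3 and C4–C4a of the pyran ring are cut together, as a cationic [4+2] (oxa-Povarov) annulation.
- Enabling feature: C2 carries O1 and a para-oxygenated aryl group, so it is the carbon of a stabilized O-aryl oxocarbenium ion. C4a lies ortho to O1 and para to the C7 oxygen of ring A, so a two-carbon (E)-enol ether can be annulated across C2 and C4a.
- Forward: an α-acetoxy aryl ether (from 4-hydroxybenzoic acid and resorcinol) and an (E)-β-aryl enol ether (from 4-bromo-2-iodophenol) close ring C in one step. The aryl bromide is then coupled with an aryl vinyl ketone, C4 is oxidized to the ketone, and all silyl ethers are removed.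
- Stereochemistry: C2 (R) comes from the chiral counter-anion in the annulation. C3 (S, trans to C2) comes from the annulation and from thermodynamic equilibration at the ketone stage. C4 is transient, and the E alkene comes from the Heck reaction.

Key step: step 7

Assumption: the sense of induction of the chiral acid cannot be predicted with confidence; the (S,S) antipode is written, and its mirror image is used if it proves to deliver the 2S series. Chromanone numbering (O1, C2, C3, C4, C4a, C8a) is used for the pyran ring throughout; ring A is the benzo ring and ring C the pyran ring.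

**Route**

Step 1
Reactants: 1 4-hydroxybenzoic acid
Product: 3 4-(triisopropylsilyloxy)benzoic acid, via triisopropylsilyl 4-(triisopropylsilyloxy)benzoate 2 (not isolated)
Conditions: iPr3SiCl (2.3 equiv), imidazole, DMF, rt; then K2CO3, MeOH/THF/H2O, rt; 1 M HCl to pH 3
Reagents that add atoms: chlorotriisopropylsilane, CC(C)[Si](Cl)(C(C)C)C(C)C
Why: Imidazole-promoted O-silylation caps both acidic OH groups, and the silyl ester, far more labile than the aryl silyl ether, is then hydrolysed selectively by mild carbonate.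

Step 2
Reactants: 4 resorcinol
Product: 5 3-(triisopropylsilyloxy)phenol
Conditions: resorcinol (3 equiv), iPr3SiCl (1 equiv), imidazole, DMF, 0 °C to rt
Reagents that add atoms: chlorotriisopropylsilane, CC(C)[Si](Cl)(C(C)C)C(C)C
Why: Statistical mono-O-silylation with the diol in excess should favour the mono-ether, which is separated from water-soluble resorcinol by extraction.

Step 3
Reactants: 3 4-(triisopropylsilyloxy)benzoic acid; 5 3-(triisopropylsilyloxy)phenol
Product: 6 3-(triisopropylsilyloxy)phenyl 4-(triisopropylsilyloxy)benzoate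
Conditions: N,N'-dicyclohexylcarbodiimide, 4-(dimethylamino)pyridine (cat.), CH2Cl2, 0 °C to rt
Reagents that add atoms: none
Why: Steglich esterification (carbodiimide activation, acyl transfer through the acylpyridinium) joins a benzoic acid to a phenol under neutral conditions that leave both aryl silyl ethers intact.

Step 4
Reactants: 6 3-(triisopropylsilyloxy)phenyl 4-(triisopropylsilyloxy)benzoate
Product: 8 racemic [4-(triisopropylsilyloxy)phenyl][3-(triisopropylsilyloxy)phenoxy]methyl acetate, via diisobutylaluminium hemiacetal 7 (not isolated)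
Conditions: iBu2AlH (1.05 equiv), CH2Cl2, −78 °C; then pyridine, 4-(dimethylamino)pyridine, Ac2O, −78 to −20 °C; chromatography on Et3N-deactivated silica
Reagents that add atoms: acetic anhydride, CC(=O)OC(C)=O
Why: Rychnovsky reductive acetylation: one hydride adds to the ester at −78 °C and the aluminium hemiacetal is O-acetylated in the cold before it can collapse, giving the α-acetoxy aryl ether while the silyl ethers stay inert.

Step 5
Reactants: 9 4-bromo-2-iodophenol
Product: 10 (4-bromo-2-iodophenoxy)triisopropylsilane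
Conditions: iPr3SiCl, imidazole, DMF, rt to 40 °C
Reagents that add atoms: chlorotriisopropylsilane, CC(C)[Si](Cl)(C(C)C)C(C)C
Why: Imidazole-promoted O-silylation of the phenol installs the hindered, acid- and base-resistant silyl ether carried to the last step.

Step 6
Reactants: 10 (4-bromo-2-iodophenoxy)triisopropylsilane; 11 2-[(E)-2-ethoxyethenyl]-4,4,5,5-tetramethyl-1,3,2-dioxaborolane
Product: 12 4-bromo-2-[(E)-2-ethoxyethenyl]-1-(triisopropylsilyloxy)benzene
Conditions: Pd(PPh3)4 (3 mol %), K3PO4 (2 M aq.), THF, 60 °C; chromatography on Et3N-deactivated silica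
Reagents that add atoms: none
Why: Suzuki–Miyaura coupling in which zerovalent palladium inserts into the C–I bond much faster than into the C–Br bond and the alkenyl group transfers with retention, so a single (E)-enol ether with the bromide intact is expected.

Step 7
Reactants: 8 racemic [4-(triisopropylsilyloxy)phenyl][3-(triisopropylsilyloxy)phenoxy]methyl acetate; 12 4-bromo-2-[(E)-2-ethoxyethenyl]-1-(triisopropylsilyloxy)benzene
Product: 15 (2R,3R,4R)-3-[5-bromo-2-(triisopropylsilyloxy)phenyl]-4-ethoxy-7-(triisopropylsilyloxy)-2-[4-(triisopropylsilyloxy)phenyl]chroman (2,3-trans-3,4-trans), via O-aryl oxocarbenium ion 13 (not isolated), via acyclic ethoxycarbenium ion 14 (not isolated)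
Conditions: (S,S)-imidodiphosphorimidate Brønsted acid (5 mol %; two (S)-3,3'-diphenyl-1,1'-bi-2-naphthol phosphoryl units bridged by NH, each phosphorus bearing an N-trifluoromethylsulfonyl imido group; aryl groups to be tuned to the substrate size), 12 (1.5 equiv, slow addition), CH2Cl2, −78 to −60 °C; Et3N quench
Reagents that add atoms: none
Why: Proposed new method: the strong chiral acid protonates the acetate of 8 and acetic acid leaves, giving O-aryl oxocarbenium ion 13 paired with the chiral imidodiphosphorimidate anion; the aryl-bearing carbon of enol ether 12 attacks C2 to form C2–C3 and ethoxycarbenium ion 14, whose C4 is attacked by the aryloxy ring carbon ortho to O1 to form C4–C4a, and loss of the arenium proton regenerates the acid. The closest known reaction types are the SnCl4-promoted oxa-Povarov annulation of aryl oxocarbenium ions with alkenes and imidodiphosphorimidate-catalysed additions of π-nucleophiles to oxocarbenium ions generated from acetates. Ring C closes by intramolecular Friedel–Crafts alkylation, a six-membered closure that is exo with respect to the C4=O+ bond (6-exo-trig) and has the arene C4a–C8a bond inside the new ring. C2 is set by the face of 13 left open by the confined anion (catalyst control), C3 by the (E) geometry of 12 together with an endo orientation of the ethoxy group that places the C3 aryl group anti to the C2 aryl group, and C4 by closure with the ethoxy group pseudo-equatorial; only C2 has to persist, because C4 becomes a carbonyl carbon and C3 is equilibrated in step 12. The step needs ionization by loss of acetate and not of the phenol (secured by the acyl leaving group), closure para to the 7-silyloxy group and not between the two ring oxygens (secured by the bulk of the triisopropylsilyl group and the lower hindrance at that carbon), and survival of the silyl ethers on the quinoid cation and next to the C4 cation (secured by the hindered silicon).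

Step 8
Reactants: 16 2,4-dihydroxybenzaldehyde
Product: 17 2,4-bis(triisopropylsilyloxy)benzaldehyde
Conditions: iPr3SiCl (2.5 equiv), imidazole, DMF, rt to 40 °C
Reagents that add atoms: chlorotriisopropylsilane, CC(C)[Si](Cl)(C(C)C)C(C)C
Why: Imidazole-promoted O-silylation in DMF protects both phenols, including the hydrogen-bonded ortho one, as is routine for salicylaldehydes.

Step 9
Reactants: 17 2,4-bis(triisopropylsilyloxy)benzaldehyde
Product: 18 racemic 1-[2,4-bis(triisopropylsilyloxy)phenyl]prop-2-en-1-ol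
Conditions: CH2=CHMgBr, THF, −78 °C; sat. aq. NH4Cl at −78 °C
Reagents that add atoms: vinylmagnesium bromide, C=C[Mg]Br
Why: Grignard 1,2-addition to the aldehyde at low temperature, where aryl-to-alkoxide silyl migration is slow; the new carbinol centre is racemic and is removed in step 10.

Step 10
Reactants: 18 racemic 1-[2,4-bis(triisopropylsilyloxy)phenyl]prop-2-en-1-ol
Product: 19 1-[2,4-bis(triisopropylsilyloxy)phenyl]prop-2-en-1-one
Conditions: activated MnO2 (excess), CH2Cl2, rt; used at once
Reagents that add atoms: none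
Why: MnO2 oxidizes the benzylic and allylic secondary alcohol to the aryl vinyl ketone under neutral conditions that spare the silyl ethers and the polymerization-prone enone.

Step 11
Reactants: 15 (2R,3R,4R)-3-[5-bromo-2-(triisopropylsilyloxy)phenyl]-4-ethoxy-7-(triisopropylsilyloxy)-2-[4-(triisopropylsilyloxy)phenyl]chroman; 19 1-[2,4-bis(triisopropylsilyloxy)phenyl]prop-2-en-1-one
Product: 20 (E)-1-[2,4-bis(triisopropylsilyloxy)phenyl]-3-{3-[(2R,3R,4R)-4-ethoxy-7-(triisopropylsilyloxy)-2-[4-(triisopropylsilyloxy)phenyl]chroman-3-yl]-4-(triisopropylsilyloxy)phenyl}prop-2-en-1-one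
Conditions: Pd(OAc)2 (5 mol %), P(o-tolyl)3 (12 mol %), Et3N, 2,6-di-tert-butyl-4-methylphenol (cat.), DMF, 85 °C
Reagents that add atoms: none
Why: Mizoroki–Heck reaction (oxidative addition of the aryl bromide to zerovalent palladium, syn insertion at the terminal enone carbon, syn β-hydride elimination) should give the (E)-chalcone; at this stage the chroman has no enolizable ketone, so the hot amine cannot open ring C or touch C2.

Step 12
Reactants: 20 (E)-1-[2,4-bis(triisopropylsilyloxy)phenyl]-3-{3-[(2R,3R,4R)-4-ethoxy-7-(triisopropylsilyloxy)-2-[4-(triisopropylsilyloxy)phenyl]chroman-3-yl]-4-(triisopropylsilyloxy)phenyl}prop-2-en-1-one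
Product: 22 (2R,3S)-3-{5-[(E)-3-[2,4-bis(triisopropylsilyloxy)phenyl]-3-oxoprop-1-en-1-yl]-2-(triisopropylsilyloxy)phenyl}-7-(triisopropylsilyloxy)-2-[4-(triisopropylsilyloxy)phenyl]chroman-4-one (2,3-trans), via C4 ethyl hemiketal 21 (not isolated)
Conditions: 2,3-dichloro-5,6-dicyano-1,4-benzoquinone (1.3 equiv), CH2Cl2/pH 7 phosphate buffer, 0 °C to rt; then Et3N (0.2 equiv), CH2Cl2, 0 °C to rt
Reagents that add atoms: water, O
Why: Oxidative cleavage of an electron-rich benzylic ether: the quinone abstracts hydride from C4–H (benzylic to the ring A carbon para to the 7-silyloxy group and α to the ethoxy oxygen), water capture gives hemiketal 21, which loses ethanol to the ketone, and the catalytic amine equilibrates C3 through the enol to the diequatorial 2,3-trans isomer while being too weak to drive ring opening at C2.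

Step 13
Reactants: 22 (2R,3S)-3-{5-[(E)-3-[2,4-bis(triisopropylsilyloxy)phenyl]-3-oxoprop-1-en-1-yl]-2-(triisopropylsilyloxy)phenyl}-7-(triisopropylsilyloxy)-2-[4-(triisopropylsilyloxy)phenyl]chroman-4-one
Product: 23 (2R,3S)-3-{5-[(E)-3-(2,4-dihydroxyphenyl)-3-oxoprop-1-en-1-yl]-2-hydroxyphenyl}-7-hydroxy-2-(4-hydroxyphenyl)chroman-4-one (CNP0183323.3)
Conditions: Bu4NF (6 equiv), AcOH (6 equiv), THF, 0 °C to rt; pH 5 work-up
Reagents that add atoms: none
Why: Fluoride desilylation removes all five aryl silyl ethers, and the acetic acid buffer keeps the phenols protonated so that neither phenoxide-driven opening of the chromanone (loss of C2) nor cyclization of the 2'-hydroxychalcone is triggered.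

**Compound list**
1 | 4-hydroxybenzoic acid | OC(=O)c1ccc(O)cc1 | starting material
2 | triisopropylsilyl 4-(triisopropylsilyloxy)benzoate | CC(C)[Si](OC(=O)c1ccc(O[Si](C(C)C)(C(C)C)C(C)C)cc1)(C(C)C)C(C)C | intermediate
3 | 4-(triisopropylsilyloxy)benzoic acid | OC(=O)c1ccc(O[Si](C(C)C)(C(C)C)C(C)C)cc1 | intermediate
4 | resorcinol | Oc1cccc(O)c1 | starting material
5 | 3-(triisopropylsilyloxy)phenol | Oc1cccc(O[Si](C(C)C)(C(C)C)C(C)C)c1 | intermediate
6 | 3-(triisopropylsilyloxy)phenyl 4-(triisopropylsilyloxy)benzoate | O=C(Oc1cccc(O[Si](C(C)C)(C(C)C)C(C)C)c1)c1ccc(O[Si](C(C)C)(C(C)C)C(C)C)cc1 | intermediate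
7 | diisobutylaluminium hemiacetal of ester 6 (racemic) | CC(C)C[Al](CC(C)C)OC(Oc1cccc(O[Si](C(C)C)(C(C)C)C(C)C)c1)c1ccc(O[Si](C(C)C)(C(C)C)C(C)C)cc1 | intermediate
8 | racemic [4-(triisopropylsilyloxy)phenyl][3-(triisopropylsilyloxy)phenoxy]methyl acetate | CC(=O)OC(Oc1cccc(O[Si](C(C)C)(C(C)C)C(C)C)c1)c1ccc(O[Si](C(C)C)(C(C)C)C(C)C)cc1 | intermediate
9 | 4-bromo-2-iodophenol | Oc1ccc(Br)cc1I | starting material
10 | (4-bromo-2-iodophenoxy)triisopropylsilane | CC(C)[Si](Oc1ccc(Br)cc1I)(C(C)C)C(C)C | intermediate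
11 | 2-[(E)-2-ethoxyethenyl]-4,4,5,5-tetramethyl-1,3,2-dioxaborolane | CCO/C=C/B1OC(C)(C)C(C)(C)O1 | starting material
12 | 4-bromo-2-[(E)-2-ethoxyethenyl]-1-(triisopropylsilyloxy)benzene | CCO/C=C/c1cc(Br)ccc1O[Si](C(C)C)(C(C)C)C(C)C | intermediate
13 | O-aryl oxocarbenium ion, [4-(triisopropylsilyloxy)benzylidene][3-(triisopropylsilyloxy)phenyl]oxonium | CC(C)[Si](Oc1ccc(C=[O+]c2cccc(O[Si](C(C)C)(C(C)C)C(C)C)c2)cc1)(C(C)C)C(C)C | intermediate
14 | acyclic ethoxycarbenium ion, ethyl{(2S,3R)-2-[5-bromo-2-(triisopropylsilyloxy)phenyl]-3-[3-(triisopropylsilyloxy)phenoxy]-3-[4-(triisopropylsilyloxy)phenyl]propylidene}oxonium | Brc1ccc(O[Si](C(C)C)(C(C)C)C(C)C)c([C@H](C=[O+]CC)[C@@H](Oc2cccc(O[Si](C(C)C)(C(C)C)C(C)C)c2)c2ccc(O[Si](C(C)C)(C(C)C)C(C)C)cc2)c1 | intermediate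
15 | (2R,3R,4R)-3-[5-bromo-2-(triisopropylsilyloxy)phenyl]-4-ethoxy-7-(triisopropylsilyloxy)-2-[4-(triisopropylsilyloxy)phenyl]chroman | Brc1ccc(O[Si](C(C)C)(C(C)C)C(C)C)c([C@@H]2[C@@H](OCC)c3ccc(O[Si](C(C)C)(C(C)C)C(C)C)cc3O[C@H]2c2ccc(O[Si](C(C)C)(C(C)C)C(C)C)cc2)c1 | intermediate
16 | 2,4-dihydroxybenzaldehyde | O=Cc1ccc(O)cc1O | starting material
17 | 2,4-bis(triisopropylsilyloxy)benzaldehyde | O=Cc1ccc(O[Si](C(C)C)(C(C)C)C(C)C)cc1O[Si](C(C)C)(C(C)C)C(C)C | intermediate
18 | racemic 1-[2,4-bis(triisopropylsilyloxy)phenyl]prop-2-en-1-ol | C=CC(O)c1ccc(O[Si](C(C)C)(C(C)C)C(C)C)cc1O[Si](C(C)C)(C(C)C)C(C)C | intermediate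
19 | 1-[2,4-bis(triisopropylsilyloxy)phenyl]prop-2-en-1-one | C=CC(=O)c1ccc(O[Si](C(C)C)(C(C)C)C(C)C)cc1O[Si](C(C)C)(C(C)C)C(C)C | intermediate
20 | (E)-1-[2,4-bis(triisopropylsilyloxy)phenyl]-3-{3-[(2R,3R,4R)-4-ethoxy-7-(triisopropylsilyloxy)-2-[4-(triisopropylsilyloxy)phenyl]chroman-3-yl]-4-(triisopropylsilyloxy)phenyl}prop-2-en-1-one | O=C(/C=C/c1ccc(O[Si](C(C)C)(C(C)C)C(C)C)c([C@@H]2[C@@H](OCC)c3ccc(O[Si](C(C)C)(C(C)C)C(C)C)cc3O[C@H]2c2ccc(O[Si](C(C)C)(C(C)C)C(C)C)cc2)c1)c1ccc(O[Si](C(C)C)(C(C)C)C(C)C)cc1O[Si](C(C)C)(C(C)C)C(C)C | intermediate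
21 | C4 ethyl hemiketal, (2R,3S)-4-ethoxy-4-hydroxy analogue of 22 (C4 undefined) | O=C(/C=C/c1ccc(O[Si](C(C)C)(C(C)C)C(C)C)c([C@@H]2C(O)(OCC)c3ccc(O[Si](C(C)C)(C(C)C)C(C)C)cc3O[C@H]2c2ccc(O[Si](C(C)C)(C(C)C)C(C)C)cc2)c1)c1ccc(O[Si](C(C)C)(C(C)C)C(C)C)cc1O[Si](C(C)C)(C(C)C)C(C)C | intermediate
22 | (2R,3S)-3-{5-[(E)-3-[2,4-bis(triisopropylsilyloxy)phenyl]-3-oxoprop-1-en-1-yl]-2-(triisopropylsilyloxy)phenyl}-7-(triisopropylsilyloxy)-2-[4-(triisopropylsilyloxy)phenyl]chroman-4-one | O=C(/C=C/c1ccc(O[Si](C(C)C)(C(C)C)C(C)C)c([C@@H]2C(=O)c3ccc(O[Si](C(C)C)(C(C)C)C(C)C)cc3O[C@H]2c2ccc(O[Si](C(C)C)(C(C)C)C(C)C)cc2)c1)c1ccc(O[Si](C(C)C)(C(C)C)C(C)C)cc1O[Si](C(C)C)(C(C)C)C(C)C | intermediate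
23 | (2R,3S)-3-{5-[(E)-3-(2,4-dihydroxyphenyl)-3-oxoprop-1-en-1-yl]-2-hydroxyphenyl}-7-hydroxy-2-(4-hydroxyphenyl)chroman-4-one | O=C(/C=C/c1ccc(O)c([C@@H]2C(=O)c3ccc(O)cc3O[C@H]2c2ccc(O)cc2)c1)c1ccc(O)cc1O | target

**Step count and risks**

Total steps: 13. Longest linear sequence: 7 steps (steps 1, 3, 4, 7, 11, 12, 13).

Steps most likely to fail:

1. Step 7. The confined acid may not accommodate two heavily silylated partners, so that the enol ether is instead consumed by acid-catalysed oligomerization, or the ion pair may give poor facial selectivity at C2. Fallback: setting out from 8 and 12, the annulation is run under the stoichiometric achiral Lewis-acid conditions established for annulating aryl oxocarbenium ions with alkenes (SnCl4, CH2Cl2, −78 °C). This should give 15 together with an equal amount of its mirror image, (2S,3S,4S)-3-[5-bromo-2-(triisopropylsilyloxy)phenyl]-4-ethoxy-7-(triisopropylsilyloxy)-2-[4-(triisopropylsilyloxy)phenyl]chroman F1. The two are separated by preparative HPLC on a polysaccharide chiral stationary phase, and the route is rejoined at 15.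

2. Step 4. The aluminium hemiacetal of an aryl ester may collapse with loss of aryloxide before it is acetylated, which leads to over-reduction and to fragmentation into aldehyde and phenol. Fallback: setting out from 5, commercial 4-hydroxybenzaldehyde is silylated (iPr3SiCl, imidazole, DMF) to 4-(triisopropylsilyloxy)benzaldehyde F2. Pivaloyl chloride is then added across the carbonyl group (ZnCl2 cat., CH2Cl2) to give chloro[4-(triisopropylsilyloxy)phenyl]methyl pivalate F3. Phenol 5 displaces the chloride in the presence of iPr2NEt to give [4-(triisopropylsilyloxy)phenyl][3-(triisopropylsilyloxy)phenoxy]methyl pivalate F4; the hindered acyl group is chosen to suppress acyl transfer to the phenol. F4 takes the place of 8 in step 7, with pivalic acid as the leaving group, and the route is rejoined at 15.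

3. Step 12. Hydride abstraction at C4 may be slow for a ring activated only by one silyloxy and one aryloxy group, and oxidation at the C2–H bond or elimination to the chromene may compete. Fallback: setting out from 20, the benzylic ethoxy group is exchanged for hydroxyl by mild acid solvolysis (pyridinium p-toluenesulfonate, THF/H2O, 40 °C) to give the (2R,3R)-chroman-4-ol F5 as a mixture of C4 epimers. F5 is oxidized with Dess–Martin periodinane (NaHCO3, CH2Cl2) and treated with catalytic Et3N as in step 12, and the route is rejoined at 22.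

**Further compounds**
F1 | step 7 | (2S,3S,4S)-3-[5-bromo-2-(triisopropylsilyloxy)phenyl]-4-ethoxy-7-(triisopropylsilyloxy)-2-[4-(triisopropylsilyloxy)phenyl]chroman (enantiomer of 15) | Brc1ccc(O[Si](C(C)C)(C(C)C)C(C)C)c([C@H]2[C@H](OCC)c3ccc(O[Si](C(C)C)(C(C)C)C(C)C)cc3O[C@@H]2c2ccc(O[Si](C(C)C)(C(C)C)C(C)C)cc2)c1
F2 | step 4 | 4-(triisopropylsilyloxy)benzaldehyde | O=Cc1ccc(O[Si](C(C)C)(C(C)C)C(C)C)cc1
F3 | step 4 | racemic chloro[4-(triisopropylsilyloxy)phenyl]methyl 2,2-dimethylpropanoate | CC(C)(C)C(=O)OC(Cl)c1ccc(O[Si](C(C)C)(C(C)C)C(C)C)cc1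
F4 | step 4 | racemic [4-(triisopropylsilyloxy)phenyl][3-(triisopropylsilyloxy)phenoxy]methyl 2,2-dimethylpropanoate | CC(C)(C)C(=O)OC(Oc1cccc(O[Si](C(C)C)(C(C)C)C(C)C)c1)c1ccc(O[Si](C(C)C)(C(C)C)C(C)C)cc1
F5 | step 12 | (E)-1-[2,4-bis(triisopropylsilyloxy)phenyl]-3-{3-[(2R,3R)-4-hydroxy-7-(triisopropylsilyloxy)-2-[4-(triisopropylsilyloxy)phenyl]chroman-3-yl]-4-(triisopropylsilyloxy)phenyl}prop-2-en-1-one (C4 epimers) | O=C(/C=C/c1ccc(O[Si](C(C)C)(C(C)C)C(C)C)c([C@@H]2C(O)c3ccc(O[Si](C(C)C)(C(C)C)C(C)C)cc3O[C@H]2c2ccc(O[Si](C(C)C)(C(C)C)C(C)C)cc2)c1)c1ccc(O[Si](C(C)C)(C(C)C)C(C)C)cc1O[Si](C(C)C)(C(C)C)C(C)C
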